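Ring B (C5–C10, labdane numbering) is opened at C5–C10. This bond joins C10, which is α to C9, and C5, which is β to the C3 carboxyl; with a temporary ketone at C9 it is the Michael bond of a 1,5-dicarbonyl array. (R)-Linalool is mapped onto C8 instead of C13: its carbinol supplies C8, the C8 methyl and the ring oxygen, its vinyl group C9 and C10. The key step, a lithium-chelate-controlled Michael cyclisation of an acyclic α-alkoxy ethyl ketone onto an (E)-enoate with allylation of the resulting enolate in the same flask, closes ring B and sets C5 and C10 from C8. C9, the pyran ring and C13 follow.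

Key step: step 7

Remark: atoms carry labdane numbers (C1 = CH2 and C2 = carboxyl of the acetic acid arm; C4 = C(CH3)2 and C3 = its carboxyl; ring B = C5–C10 with methyl groups on C8 and C10; pyran = O, C8, C9, C11, C12, C13). The SMILES is read as 5R,8R,9S,10S,13R, that is H-9 on the face of ring B that carries the C8 and C10 methyl groups (called β; the other face α) and a cis-fused pyran, and the route is built for this isomer.

Step 1
Reactants: 1 (R)-(−)-linalool
Product: 2 (2R)-6-methyl-2-(oxiran-2-yl)hept-5-en-2-ol (both epoxide epimers)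
Conditions: VO(acac)2 (2 mol %), t-BuOOH, CH2Cl2, 0 °C → rt
Reagents that add atoms: tert-butyl hydroperoxide, CC(C)(C)OO
Why: Hydroxyl-directed epoxidation of an allylic alcohol, in which the metal-bound alkylperoxide is delivered only to the vinyl group next to the carbinol and the trisubstituted alkene is left; the uncontrolled epoxide centre (later C9) is erased in step 3, and C8 comes from the chiral pool.

Step 2
Reactants: 2 (2R)-6-methyl-2-(oxiran-2-yl)hept-5-en-2-ol
Product: 3 (4R)-4,8-dimethylnon-7-ene-3,4-diol (both C3 epimers)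
Conditions: CH3MgBr (3 equiv), CuI (10 mol %), THF, −30 → 0 °C; then H2O
Reagents that add atoms: methylmagnesium bromide, C[Mg]Br
Why: Copper-catalysed SN2 opening of the terminal epoxide at its CH2 carbon by the Grignard reagent (one equivalent is used up by the hydroxyl group) turns the vinyl group of linalool into an ethyl carbinol (C10 and C20); no lasting stereocentre is formed.

Step 3
Reactants: 3 (4R)-4,8-dimethylnon-7-ene-3,4-diol
Product: 4 (4R)-4-hydroxy-4,8-dimethylnon-7-en-3-one
Conditions: Dess–Martin periodinane, CH2Cl2, 0 °C → rt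
Reagents that add atoms: none
Why: Dess–Martin oxidation of the secondary alcohol gives the α-hydroxy ethyl ketone and removes the uncontrolled carbinol centre, while the tertiary carbinol C8 cannot be oxidised.

Step 4
Reactants: 4 (4R)-4-hydroxy-4,8-dimethylnon-7-en-3-one
Product: 5 (4R)-4-(methoxymethoxy)-4,8-dimethylnon-7-en-3-one
Conditions: MOMCl, i-Pr2NEt, n-Bu4NI (cat.), CH2Cl2, 40 °C
Reagents that add atoms: chloromethyl methyl ether, COCCl
Why: O-Alkylation of the tertiary α-ketol with the α-chloro ether (MOM protection) under an amine base that does not enolise the ketone; it installs the chelating ether used in step 7 and masks O-8 until step 14.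

Step 5
Reactants: 5 (4R)-4-(methoxymethoxy)-4,8-dimethylnon-7-en-3-one
Product: 7 (4R)-4-(methoxymethoxy)-4-methyl-5-oxoheptanal, via ozonide 6 (not isolated)
Conditions: O3, CH2Cl2, −78 °C; then PPh3, −78 °C → rt
Reagents that add atoms: ozone, [O-][O+]=O
Why: Ozonolysis of the only C=C bond with reductive work-up cuts the prenyl terminus down to the C5 aldehyde; no stereocentre is formed.

Step 6
Reactants: 7 (4R)-4-(methoxymethoxy)-4-methyl-5-oxoheptanal
Product: 8 methyl (2E,6R)-6-(methoxymethoxy)-2,6-dimethyl-7-oxonon-2-enoate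
Conditions: Ph3P=C(CH3)CO2CH3, toluene, 60 °C
Reagents that add atoms: methyl 2-(triphenyl-λ5-phosphanylidene)propanoate, COC(=O)C(C)=P(c1ccccc1)(c1ccccc1)c1ccccc1
Why: Wittig olefination with the stabilised α-methyl ylide should react with the aldehyde only (the ketone sits next to a quaternary carbon) and give the (E)-enoate, which brings in C4, one C4 methyl and C3.

Step 7
Reactants: 8 methyl (2E,6R)-6-(methoxymethoxy)-2,6-dimethyl-7-oxonon-2-enoate
Product: 10 methyl 2-[(1S,2S,4R)-4-(methoxymethoxy)-2,4-dimethyl-3-oxo-2-(prop-2-en-1-yl)cyclohexyl]propanoate (both epimers at the propanoate α-carbon), via lithium enolate 9 (not isolated)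
Conditions: LiN(SiMe3)2 (1.1 equiv), THF, −78 → 0 °C; then CH2=CHCH2Br, DMPU, 0 °C → rt
Reagents that add atoms: allyl bromide, C=CCBr
Why: LiN(SiMe3)2 forms the (Z)-lithium enolate of the ethyl ketone, its lithium held in a five-membered chelate by the ether oxygen on C8; the enolate carbon C10 then adds to C5 of the (E)-enoate and proton transfer from C10 gives the tetrasubstituted ketone enolate 9, which is C-allylated. The closest known reaction type is the base-mediated intramolecular Michael addition of a ketone enolate to an enoate, followed by enolate alkylation in the same flask. Ring B closes in the 6-(enolendo)-exo-trig mode through a chair-like transition state. C5 is controlled by the chelate: with O-8 in the enolate plane the C8 methyl is pseudoaxial, the chain that carries the enoate lies on the other face, and with the enoate pseudoequatorial the C5 side chain ends cis to the C8 methyl. C10 is controlled in the allylation, which takes place anti to the bulky C5 side chain (pseudoaxial because of A(1,2) strain with the C10 methyl) and away from the C8 methyl, so that allyl ends trans and the C10 methyl cis to both. The step needs face selectivity at C5 relative to the linalool-derived C8 and a single site of enolisation; the lithium chelate and the quaternary C8 (only C10 can be deprotonated) should secure them.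

Step 8
Reactants: 10 methyl 2-[(1S,2S,4R)-4-(methoxymethoxy)-2,4-dimethyl-3-oxo-2-(prop-2-en-1-yl)cyclohexyl]propanoate
Product: 11 methyl 2-[(1R,2S,4R)-4-(methoxymethoxy)-2,4-dimethyl-3-oxo-2-(prop-2-en-1-yl)cyclohexyl]-2-methylpropanoate
Conditions: LiN(i-Pr)2, THF/DMPU, −78 °C; CH3I, −78 → −20 °C
Reagents that add atoms: iodomethane, CI
Why: Ester enolate alkylation at the only enolisable position left (the ketone now lies between two quaternary carbons) makes C4 quaternary and removes its stereocentre.

Step 9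
Reactants: 11 methyl 2-[(1R,2S,4R)-4-(methoxymethoxy)-2,4-dimethyl-3-oxo-2-(prop-2-en-1-yl)cyclohexyl]-2-methylpropanoate
Product: 12 methyl 2-[(1R,2S,3R,4R)-3-hydroxy-4-(methoxymethoxy)-2,4-dimethyl-2-(prop-2-en-1-yl)cyclohexyl]-2-methylpropanoate
Conditions: NaBH4, CH3OH, 0 °C → rt
Reagents that add atoms: none
Why: Borohydride reduction of the α-alkoxy ketone, with hydride expected to enter anti to the two axial methyl groups (9β-OH); the configuration of this carbinol is of no consequence because C9 becomes a radical in step 11.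

Step 10
Reactants: 12 methyl 2-[(1R,2S,3R,4R)-3-hydroxy-4-(methoxymethoxy)-2,4-dimethyl-2-(prop-2-en-1-yl)cyclohexyl]-2-methylpropanoate
Product: 14 methyl 2-[(1R,2S,3R,4R)-4-(methoxymethoxy)-2,4-dimethyl-3-{[(methylsulfanyl)carbonothioyl]oxy}-2-(prop-2-en-1-yl)cyclohexyl]-2-methylpropanoate, via sodium xanthate 13 (not isolated)
Conditions: NaH, THF, 0 °C; CS2; then CH3I, rt
Reagents that add atoms: carbon disulfide, S=C=S; iodomethane, CI
Why: Xanthate formation (alkoxide addition to CS2, then S-methylation) gives the Barton–McCombie-type radical precursor; C8 and C10 carry no hydrogen, so Chugaev elimination cannot occur, and no stereocentre changes.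

Step 11
Reactants: 14 methyl 2-[(1R,2S,3R,4R)-4-(methoxymethoxy)-2,4-dimethyl-3-{[(methylsulfanyl)carbonothioyl]oxy}-2-(prop-2-en-1-yl)cyclohexyl]-2-methylpropanoate
Product: 15 methyl 2-[(1R,2S,3S,4R)-4-(methoxymethoxy)-2,4-dimethyl-3-(3-oxobutyl)-2-(prop-2-en-1-yl)cyclohexyl]-2-methylpropanoate
Conditions: CH2=CHCOCH3 (10 equiv), Bu3SnH (slow addition), AIBN, benzene, 80 °C
Reagents that add atoms: but-3-en-2-one, C=CC(C)=O
Why: Giese reaction: the C9 radical released from the xanthate should add to the enone from the α face, because the axial methyl groups on C8 and C10 flank the β lobe, which places C11 axial (α) and H-9 β, on the side of both methyl groups.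

Step 12
Reactants: 15 methyl 2-[(1R,2S,3S,4R)-4-(methoxymethoxy)-2,4-dimethyl-3-(3-oxobutyl)-2-(prop-2-en-1-yl)cyclohexyl]-2-methylpropanoate
Product: 17 methyl 2-[(1R,2S,3S,4R)-2-(2-methoxy-2-oxoethyl)-4-(methoxymethoxy)-2,4-dimethyl-3-(3-oxobutyl)cyclohexyl]-2-methylpropanoate, via aldehyde 16 (not isolated)
Conditions: O3, NaOH (2.5 M in CH3OH), CH2Cl2, −78 °C
Reagents that add atoms: ozone, [O-][O+]=O; methanol, CO
Why: Ozonolysis in methanolic NaOH cleaves the allyl group and oxidises the methyl hemiacetal of the resulting aldehyde to the methyl ester in the same flask, which turns allyl into CH2CO2CH3 (C1–C2); no stereocentre is touched.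

Step 13
Reactants: 17 methyl 2-[(1R,2S,3S,4R)-2-(2-methoxy-2-oxoethyl)-4-(methoxymethoxy)-2,4-dimethyl-3-(3-oxobutyl)cyclohexyl]-2-methylpropanoate
Product: 18 methyl 2-[(1R,2S,3S,4R)-3-(3-hydroxy-3-methylpent-4-en-1-yl)-2-(2-methoxy-2-oxoethyl)-4-(methoxymethoxy)-2,4-dimethylcyclohexyl]-2-methylpropanoate (both C13 epimers)
Conditions: CH2=CHMgBr (1.2 equiv), THF, −78 °C; then H2O
Reagents that add atoms: vinylmagnesium bromide, C=C[Mg]Br
Why: Grignard 1,2-addition to the methyl ketone, faster at low temperature than addition to either ester, gives the tertiary allylic alcohol; C13 forms without control here and is corrected in step 14.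

Step 14
Reactants: 18 methyl 2-[(1R,2S,3S,4R)-3-(3-hydroxy-3-methylpent-4-en-1-yl)-2-(2-methoxy-2-oxoethyl)-4-(methoxymethoxy)-2,4-dimethylcyclohexyl]-2-methylpropanoate
Product: 19 methyl 2-[(2R,4aS,5S,6R,8aR)-2-ethenyl-5-(2-methoxy-2-oxoethyl)-2,5,8a-trimethyloctahydro-2H-chromen-6-yl]-2-methylpropanoate
Conditions: CF3CO2H, CH2Cl2, −20 → 0 °C
Reagents that add atoms: none
Why: Acid-mediated SN1 cycloetherification: the tertiary allylic alcohol ionises to an allylic cation that is captured by O-8 with loss of the methoxymethyl group, the ring fusion is necessarily cis because C11 is axial and O-8 equatorial on the same face of ring B, and C13 is set under thermodynamic control through reversible ionisation of the tertiary allylic ether, the epimer with axial vinyl and equatorial methyl on the chair pyran being expected to predominate because vinyl is the smaller group in the 1,3-diaxial position opposite C7.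

Step 15
Reactants: 19 methyl 2-[(2R,4aS,5S,6R,8aR)-2-ethenyl-5-(2-methoxy-2-oxoethyl)-2,5,8a-trimethyloctahydro-2H-chromen-6-yl]-2-methylpropanoate
Product: 20 2-[(2R,4aS,5S,6R,8aR)-5-(carboxymethyl)-2-ethenyl-2,5,8a-trimethyloctahydro-2H-chromen-6-yl]-2-methylpropanoic acid (CNP0186744.1)
Conditions: NaSC2H5, DMF, 90 °C; then 1 M HCl to pH 3
Reagents that add atoms: none
Why: SN2 demethylation of both methyl esters by thiolate (attack at the methyl carbon is insensitive to the shielding of the C3 carboxyl), followed by acidification, should give the diacid without touching a stereocentre or the tertiary allylic ether.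

Compound list
1 | (R)-(−)-linalool, (3R)-3,7-dimethylocta-1,6-dien-3-ol | C=C[C@](C)(O)CCC=C(C)C | starting material
2 | (2R)-6-methyl-2-(oxiran-2-yl)hept-5-en-2-ol (both epoxide epimers) | C1OC1[C@](C)(O)CCC=C(C)C | intermediate
3 | (4R)-4,8-dimethylnon-7-ene-3,4-diol (both C3 epimers) | CCC(O)[C@](C)(O)CCC=C(C)C | intermediate
4 | (4R)-4-hydroxy-4,8-dimethylnon-7-en-3-one | CCC(=O)[C@](C)(O)CCC=C(C)C | intermediate
5 | (4R)-4-(methoxymethoxy)-4,8-dimethylnon-7-en-3-one | CCC(=O)[C@](C)(OCOC)CCC=C(C)C | intermediate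
6 | (4R)-6-(5,5-dimethyl-1,2,4-trioxolan-3-yl)-4-(methoxymethoxy)-4-methylhexan-3-one (ozonide) | CCC(=O)[C@](C)(OCOC)CCC1OOC(C)(C)O1 | intermediate
7 | (4R)-4-(methoxymethoxy)-4-methyl-5-oxoheptanal | CCC(=O)[C@](C)(OCOC)CCC=O | intermediate
8 | methyl (2E,6R)-6-(methoxymethoxy)-2,6-dimethyl-7-oxonon-2-enoate | CCC(=O)[C@](C)(OCOC)CC/C=C(\C)C(=O)OC | intermediate
9 | lithium enolate, methyl 2-[(1S,4R)-3-(lithiooxy)-4-(methoxymethoxy)-2,4-dimethylcyclohex-2-en-1-yl]propanoate (both epimers at the propanoate α-carbon) | [Li]OC1=C(C)[C@H](C(C)C(=O)OC)CC[C@@]1(C)OCOC | intermediate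
10 | methyl 2-[(1S,2S,4R)-4-(methoxymethoxy)-2,4-dimethyl-3-oxo-2-(prop-2-en-1-yl)cyclohexyl]propanoate (both epimers at the propanoate α-carbon) | O=C1[C@@](C)(CC=C)[C@H](C(C)C(=O)OC)CC[C@@]1(C)OCOC | intermediate
11 | methyl 2-[(1R,2S,4R)-4-(methoxymethoxy)-2,4-dimethyl-3-oxo-2-(prop-2-en-1-yl)cyclohexyl]-2-methylpropanoate | O=C1[C@@](C)(CC=C)[C@H](C(C)(C)C(=O)OC)CC[C@@]1(C)OCOC | intermediate
12 | methyl 2-[(1R,2S,3R,4R)-3-hydroxy-4-(methoxymethoxy)-2,4-dimethyl-2-(prop-2-en-1-yl)cyclohexyl]-2-methylpropanoate | O[C@@H]1[C@@](C)(CC=C)[C@H](C(C)(C)C(=O)OC)CC[C@@]1(C)OCOC | intermediate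
13 | sodium xanthate, sodium O-alkyl carbonodithioate of alcohol 12 at the ring carbinol | [Na+].[S-]C(=S)O[C@@H]1[C@@](C)(CC=C)[C@H](C(C)(C)C(=O)OC)CC[C@@]1(C)OCOC | intermediate
14 | methyl 2-[(1R,2S,3R,4R)-4-(methoxymethoxy)-2,4-dimethyl-3-{[(methylsulfanyl)carbonothioyl]oxy}-2-(prop-2-en-1-yl)cyclohexyl]-2-methylpropanoate | CSC(=S)O[C@@H]1[C@@](C)(CC=C)[C@H](C(C)(C)C(=O)OC)CC[C@@]1(C)OCOC | intermediate
15 | methyl 2-[(1R,2S,3S,4R)-4-(methoxymethoxy)-2,4-dimethyl-3-(3-oxobutyl)-2-(prop-2-en-1-yl)cyclohexyl]-2-methylpropanoate | CC(=O)CC[C@H]1[C@@](C)(CC=C)[C@H](C(C)(C)C(=O)OC)CC[C@@]1(C)OCOC | intermediate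
16 | methyl 2-[(1R,2S,3S,4R)-4-(methoxymethoxy)-2,4-dimethyl-3-(3-oxobutyl)-2-(2-oxoethyl)cyclohexyl]-2-methylpropanoate | CC(=O)CC[C@H]1[C@@](C)(CC=O)[C@H](C(C)(C)C(=O)OC)CC[C@@]1(C)OCOC | intermediate
17 | methyl 2-[(1R,2S,3S,4R)-2-(2-methoxy-2-oxoethyl)-4-(methoxymethoxy)-2,4-dimethyl-3-(3-oxobutyl)cyclohexyl]-2-methylpropanoate | CC(=O)CC[C@H]1[C@@](C)(CC(=O)OC)[C@H](C(C)(C)C(=O)OC)CC[C@@]1(C)OCOC | intermediate
18 | methyl 2-[(1R,2S,3S,4R)-3-(3-hydroxy-3-methylpent-4-en-1-yl)-2-(2-methoxy-2-oxoethyl)-4-(methoxymethoxy)-2,4-dimethylcyclohexyl]-2-methylpropanoate (both C13 epimers) | C=CC(C)(O)CC[C@H]1[C@@](C)(CC(=O)OC)[C@H](C(C)(C)C(=O)OC)CC[C@@]1(C)OCOC | intermediate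
19 | methyl 2-[(2R,4aS,5S,6R,8aR)-2-ethenyl-5-(2-methoxy-2-oxoethyl)-2,5,8a-trimethyloctahydro-2H-chromen-6-yl]-2-methylpropanoate | C=C[C@@]1(C)CC[C@H]2[C@@](C)(CC(=O)OC)[C@H](C(C)(C)C(=O)OC)CC[C@@]2(C)O1 | intermediate
20 | 2-[(2R,4aS,5S,6R,8aR)-5-(carboxymethyl)-2-ethenyl-2,5,8a-trimethyloctahydro-2H-chromen-6-yl]-2-methylpropanoic acid | C=C[C@@]1(C)CC[C@H]2[C@@](C)(CC(=O)O)[C@H](C(C)(C)C(=O)O)CC[C@@]2(C)O1 | target

Total step count: 15. Longest linear sequence: 15 steps (1 → 20).

Steps most likely to fail

Step 7: the lithium chelate between the enolate oxygen and the C8 ether oxygen may not hold, or the Michael addition may become reversible, so that C5 forms with the wrong sense relative to C8; allylation may also overtake the proton transfer. The fallback replaces ether chelation by an alkoxide-directed dianion cyclisation. Setting out from 8, the MOM group is removed (HCl, CH3OH) to give methyl (2E,6R)-6-hydroxy-2,6-dimethyl-7-oxonon-2-enoate F1. Its dilithium alkoxide–enolate (LiN(SiMe3)2, 2.2 equiv), in which lithium bridges the two neighbouring oxygens rigidly, is cyclised and allylated in one flask to methyl 2-[(1S,2S,4R)-4-hydroxy-2,4-dimethyl-3-oxo-2-(prop-2-en-1-yl)cyclohexyl]propanoate F2. The MOM ether is then put back (MOMCl, i-Pr2NEt) to come back at 10.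

Step 11: the C9 radical lies between two quaternary carbons and may take a hydrogen atom from Bu3SnH before it adds to the enone (plain deoxygenation), or may add from the β face. The fallback is an addition–fragmentation chain that needs no hydride donor. Setting out from 14, reaction with (E)-4-(tributylstannyl)but-3-en-2-one and (Bu3Sn)2 under irradiation should give methyl 2-[(1R,2S,3S,4R)-4-(methoxymethoxy)-2,4-dimethyl-3-[(1E)-3-oxobut-1-en-1-yl]-2-(prop-2-en-1-yl)cyclohexyl]-2-methylpropanoate F3. Conjugate reduction of the enone with [(Ph3P)CuH]6 returns to 15.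

Step 14: the allylic cation may eliminate to dienes, or the equilibrium at C13 may not favour the wanted epimer strongly enough. The fallback forms the C13–vinyl bond kinetically at a ring oxocarbenium ion instead of forming the C13–O bond at an allylic cation. Setting out from 17, p-TsOH in CH3OH removes the MOM group and closes the bicyclic methyl ketal methyl 2-[(4aS,5S,6R,8aR)-2-methoxy-5-(2-methoxy-2-oxoethyl)-2,5,8a-trimethyloctahydro-2H-chromen-6-yl]-2-methylpropanoate F4. CH2=CHBF3K with BF3·OEt2 in CH3CN then replaces methoxide by vinyl through axial attack on the oxocarbenium ion, which comes back at 19.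

Further compounds
F1 | step 7 | methyl (2E,6R)-6-hydroxy-2,6-dimethyl-7-oxonon-2-enoate | CCC(=O)[C@](C)(O)CC/C=C(\C)C(=O)OC
F2 | step 7 | methyl 2-[(1S,2S,4R)-4-hydroxy-2,4-dimethyl-3-oxo-2-(prop-2-en-1-yl)cyclohexyl]propanoate (both epimers at the propanoate α-carbon) | O=C1[C@@](C)(CC=C)[C@H](C(C)C(=O)OC)CC[C@@]1(C)O
F3 | step 11 | methyl 2-[(1R,2S,3S,4R)-4-(methoxymethoxy)-2,4-dimethyl-3-[(1E)-3-oxobut-1-en-1-yl]-2-(prop-2-en-1-yl)cyclohexyl]-2-methylpropanoate | CC(=O)/C=C/[C@H]1[C@@](C)(CC=C)[C@H](C(C)(C)C(=O)OC)CC[C@@]1(C)OCOC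
F4 | step 14 | methyl 2-[(4aS,5S,6R,8aR)-2-methoxy-5-(2-methoxy-2-oxoethyl)-2,5,8a-trimethyloctahydro-2H-chromen-6-yl]-2-methylpropanoate (either configuration at the ketal carbon) | COC1(C)CC[C@H]2[C@@](C)(CC(=O)OC)[C@H](C(C)(C)C(=O)OC)CC[C@@]2(C)O1
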